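The numbers in the tables stem from a simulated flask on assumed constants; scatter was added.

| flask | solid electrophile | nucleophile | remark | time |
|---|---|---|---|---|
| Saturday's | 20 mM | 22 mM | run made earlier |  |
| Monday's | 20 mM | 30 mM | run made earlier |  |
| Sunday's | 20 mM | 31 mM | run made earlier |  |
| alder | 20 mM | 42.0 mM |  | 4.0 h |
| oak | 20 mM | 21.0 mM |  | 4.0 h |

- Saturday's (time / min: solid electrophile / %, product / %): 10.0: 91.1, 1.1; 30.0: 76.0, 3.8; 60.0: 56.4, 12.0; 80.0: 45.7, 18.7; 120: 23.2, 30.0
- Monday's (time / min: solid electrophile / %, product / %): 25.0: 78.9, 4.6; 50.0: 61.7, 11.8; 80.0: 44.0, 24.0; 90.0: 38.0, 27.7; 120: 22.0, 38.5
- Sunday's (time / min: solid electrophile / %, product / %): 10.0: 91.2, 1.2; 30.0: 74.6, 6.1; 60.0: 55.7, 16.1; 80.0: 43.2, 25.1; 120: 21.4, 39.9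

(standard deviation of a reading: 0.5 percentage points)

- the numbers in the tables scatter by 0.5 percentage points (one standard deviation)
- at the start none of the solid electrophile is in solution
- what has only dissolved of solid electrophile counts as not reacted

- part of the solid electrophile that has reacted (what has only dissolved counts as not reacted) at the end, alder
- part of the solid electrophile that has reacted (what has only dissolved counts as not reacted) at the end, oak
- what raising the concentration of nucleophile from its lowest to its highest value here does to the part of the solid electrophile that has reacted (what has only dissolved counts as not reacted) (changes below 5 percentage points count as none) (it rises / it falls / no change)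

**Reading time.** Read at 4.0 h, alder and oak show what their nucleophile has paid for, so ask the price first.

**The price.** Suppose the product pace, divided by the dissolved fraction (the charge minus solid minus product), follows the free nucleophile. In Saturday's run that ratio goes from 0.0106 /min between the second and third readings to 0.00686 /min between the last two, a factor of 0.650. For the free nucleophile to shrink that much, each product must cost 2.00 nucleophile, the nucleophile price. Sunday's ratio falls by a factor of 0.749, which gives 1.61, so these are rough readings.

**Turned round.** At Saturday's price, the charge of nucleophile pays for a fraction 52.4% of the solid electrophile in oak, and 105% in alder. Carrying Monday's last pace to 4.0 h gives 81.7%, my figure for alder, while I put oak just under its mark. For no change, oak's mark would have to lie within 5 percentage points of that figure, which needs a price of 1.37. Both readings lie above it, so I expect a rise.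

**The result.** The forecast gives 89% for alder and 60% for oak and says it rises, with “More nucleophile raises conversion.” The flasks give 80.1% and 47.7%: it rises, by 32 points, and the difference in nucleophile charged is the main reason.

    solid electrophile ⇌ electrophile, rate k1*(cs1 - [electrophile]) while solid is left; crystals form when [electrophile] > cs1 (solubility = 19.0 mM, k = 1.60 × 10⁻⁴ /s)
    nucleophile + acid set free ⇌ protonated nucleophile, settled at all times (K = 6300 /M)
    nucleophile + acid set free ⇌ idle adduct, settled at all times (K = 61.0 /M)
    electrophile + nucleophile → acid set free + product (k = 0.00940 /M/s)

**What it paid.** Oak's 47.7% lies under its mark. Without the joining of nucleophile and acid set free to protonated nucleophile, oak reaches 58.9%, and ten times the time gives 68.0%, so that joining and the time given act together on oak's answer. Given that longer time, oak passes its mark, so the mark belongs to this reading time and is no wall. In a neighbour flask, like oak but with 50 mM of solid electrophile, the mark is 20.9%, and the computed answer is 19.4%.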